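**Retrosynthetic overview**
- Last bond made: the allylic C–OH of the (E)-4-hydroxy-3-methylbut-2-enyl arm, by palladium-catalysed hydroxylative opening of a 2-isopropenyl-2,3-dihydrobenzofuran (allylic C–O made, aryl ether C–O broken, phenol released).
- That dihydrofuran ring is the only ring formed (step 4) and is opened again in step 6. It comes from a Larock annulation of an ortho-iodophenol with isoprene; the benzene ring is bought as 4-hydroxy-3,5-diiodobenzoic acid.
- The ketone arm is attached by hydroboration/B-alkyl Suzuki coupling of a chiral diene diol; its secondary alcohol is oxidised to the enone only after the phenol is masked.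
- The diene diol (methyl stereocentre) comes from Brown anti-crotylboration of (E)-4-hydroxy-4-methylpent-2-enal, made by cross-metathesis of 2-methylbut-3-en-2-ol with crotonaldehyde.

Assumption: the ring carbon C2 of the temporary dihydrofuran in 15 and 16 is formed as both epimers and is written without a descriptor, because step 6 removes it.

**Step 1**
Reactants: 1 2-methylbut-3-en-2-ol; 2 (E)-but-2-enal (crotonaldehyde)
Product: 3 (2E)-4-hydroxy-4-methylpent-2-enal
Conditions: RuCl2(H2IMes)(=CH-C6H4-2-OiPr) (second-generation Hoveyda–Grubbs catalyst, 3 mol%), 2 (3 equiv), CH2Cl2, 40 °C, 12 h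
Reagents that add atoms: none
Why: Olefin cross-metathesis: the tertiary allylic alcohol does not homodimerise and the enal is in excess (crotonaldehyde releases propene), so the conjugated E-enal forms selectively (E:Z > 20:1 expected); no stereocentre is formed.

**Step 2**
Reactants: 3 (2E)-4-hydroxy-4-methylpent-2-enal; 4 (E)-but-2-ene; 5 (+)-B-methoxydiisopinocampheylborane (from (−)-α-pinene)
Product: 9 (3E,5S,6R)-2,6-dimethylocta-3,7-diene-2,5-diol, via (E)-crotylpotassium 6 (not isolated), via (E)-crotyldiisopinocampheylborane 7 (not isolated), via diisopinocampheylborinate ester 8 (not isolated)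
Conditions: 4, n-BuLi, KOt-Bu, THF, −78 to −45 °C; 5, −78 °C; BF3·OEt2, −78 °C; 3 (0.5 equiv relative to 7), −78 °C, 4 h; NaOH, H2O2, 0 °C to rt
Reagents that add atoms: none
Why: Brown crotylboration: the (E)-crotylborane reacts through a chair Zimmerman–Traxler transition state to give the anti adduct, and the isopinocampheyl groups of the (−)-α-pinene series direct it to the Re face of the aldehyde, which sets C5 as S and therefore the methyl-bearing C6 as R (the only stereocentre kept to the target; dr ≥ 20:1 and ≥ 92% ee expected), the hindered tertiary hydroxyl being tolerated at −78 °C with two equivalents of 7.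

**Step 3**
Reactants: 9 (3E,5S,6R)-2,6-dimethylocta-3,7-diene-2,5-diol; 10 9-borabicyclo[3.3.1]nonane (9-BBN); 11 4-hydroxy-3,5-diiodobenzoic acid
Product: 13 4-hydroxy-3-[(3R,4R,5E)-4,7-dihydroxy-3,7-dimethyloct-5-en-1-yl]-5-iodobenzoic acid, via B-alkyl-9-BBN adduct 12 (not isolated)
Conditions: 10 (3.5 equiv), THF, 0 °C to rt; then 11 (2.5 equiv), PdCl2(dppf) (5 mol%), K3PO4 (3 M aq), DMF, 50 °C; pH 4 work-up
Reagents that add atoms: none
Why: Hydroboration then B-alkyl Suzuki–Miyaura coupling: 9-BBN adds only to the monosubstituted alkene with boron on the terminal carbon (the internal alkene between two carbinol carbons is too hindered), and the borane, limiting against an excess of the cheap symmetric diiodide, couples once under PdCl2(dppf), which suppresses β-hydride elimination; both stereocentres are untouched (C4 becomes R only by a change of priorities).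

**Step 4**
Reactants: 13 4-hydroxy-3-[(3R,4R,5E)-4,7-dihydroxy-3,7-dimethyloct-5-en-1-yl]-5-iodobenzoic acid; 14 isoprene (2-methylbuta-1,3-diene)
Product: 15 7-[(3R,4R,5E)-4,7-dihydroxy-3,7-dimethyloct-5-en-1-yl]-2-(prop-1-en-2-yl)-2,3-dihydro-1-benzofuran-5-carboxylic acid
Conditions: 14 (5 equiv), Pd(OAc)2 (5 mol%), NaHCO3 (4 equiv), n-Bu4NCl (1 equiv), DMF, 65 °C, sealed tube, 24 h
Reagents that add atoms: none
Why: Larock diene heteroannulation: the arylpalladium iodide adds its aryl group to the unsubstituted vinyl terminus of isoprene and the neighbouring phenoxide attacks the proximal carbon of the π-allylpalladium, forming the aryl ether C–O bond and the dihydrofuran ring; the new ring carbon C2 forms as both epimers, which is harmless because step 6 removes it, and the ring masks the phenol for step 5 while storing the five carbons of the allylic alcohol arm.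

**Step 5**
Reactants: 15 7-[(3R,4R,5E)-4,7-dihydroxy-3,7-dimethyloct-5-en-1-yl]-2-(prop-1-en-2-yl)-2,3-dihydro-1-benzofuran-5-carboxylic acid
Product: 16 7-[(3R,5E)-7-hydroxy-3,7-dimethyl-4-oxooct-5-en-1-yl]-2-(prop-1-en-2-yl)-2,3-dihydro-1-benzofuran-5-carboxylic acid
Conditions: Dess–Martin periodinane (1.3 equiv), CH2Cl2, 0 °C to rt
Reagents that add atoms: none
Why: Dess–Martin oxidation: the secondary allylic alcohol is oxidised to the E-enone under near-neutral conditions, the tertiary alcohol cannot be oxidised, the phenol is masked as the ether, and the methyl stereocentre now α to the ketone is not epimerised by the weakly acidic medium.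

**Step 6**
Reactants: 16 7-[(3R,5E)-7-hydroxy-3,7-dimethyl-4-oxooct-5-en-1-yl]-2-(prop-1-en-2-yl)-2,3-dihydro-1-benzofuran-5-carboxylic acid
Product: 18 4-hydroxy-3-[(2E)-4-hydroxy-3-methylbut-2-en-1-yl]-5-[(3R,5E)-7-hydroxy-3,7-dimethyl-4-oxooct-5-en-1-yl]benzoic acid, via allylic hydrogencarbonate 17 (not isolated)
Conditions: Pd2(dba)3 (2.5 mol%), DPEphos (6 mol%), KHCO3 (3 equiv), THF–H2O (1:1), 40 °C, slow N2 sweep, about 4 h; then 0.5 M HCl to pH 4, 0 °C
Reagents that add atoms: potassium hydrogencarbonate, [K+].OC(=O)[O-] (gives the hydroxyl oxygen)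
Why: Proposed new method: zerovalent palladium ionises the allylic aryl ether bond (C2–O) of the 2-isopropenyl-2,3-dihydrobenzofuran, the para-carboxyphenoxide acting as leaving group as in palladium-catalysed deallylation of allyl aryl ethers, to give a 1-(arylmethyl)-2-methyl-π-allylpalladium cation; return of the phenoxide only re-forms 16, whereas hydrogencarbonate attacks the unhindered CH2 terminus to give 17, which loses CO2 (swept out) so that the new allylic C–O bond is not re-ionised and the phenol stays as its potassium salt, and the preferred syn π-allyl (arylmethyl cis to the central methyl) gives the E alkene with no stereocentre touched below about pH 10; closest known reaction types: Tsuji–Trost allylic substitution with hydrogencarbonate as hydroxide equivalent and the reverse of the C–O ring closure of the Larock annulation.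

**Compound list**
1 | 2-methylbut-3-en-2-ol | C=CC(C)(C)O | starting material
2 | (E)-but-2-enal | C/C=C/C=O | starting material
3 | (2E)-4-hydroxy-4-methylpent-2-enal | CC(C)(O)/C=C/C=O | intermediate
4 | (E)-but-2-ene | C/C=C/C | starting material
5 | (+)-B-methoxydiisopinocampheylborane | COB([C@H]1C[C@H]2C[C@@H]([C@@H]1C)C2(C)C)[C@H]1C[C@H]2C[C@@H]([C@@H]1C)C2(C)C | starting material
6 | (E)-crotylpotassium (not isolated) | [K+].C/C=C/[CH2-] | intermediate
7 | (E)-crotyldiisopinocampheylborane (not isolated) | C/C=C/CB([C@H]1C[C@H]2C[C@@H]([C@@H]1C)C2(C)C)[C@H]1C[C@H]2C[C@@H]([C@@H]1C)C2(C)C | intermediate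
8 | (3E,5S,6R)-5-[(diisopinocampheylboranyl)oxy]-2,6-dimethylocta-3,7-dien-2-ol (not isolated) | C=C[C@@H](C)[C@@H](OB([C@H]1C[C@H]2C[C@@H]([C@@H]1C)C2(C)C)[C@H]1C[C@H]2C[C@@H]([C@@H]1C)C2(C)C)/C=C/C(C)(C)O | intermediate
9 | (3E,5S,6R)-2,6-dimethylocta-3,7-diene-2,5-diol | C=C[C@@H](C)[C@@H](O)/C=C/C(C)(C)O | intermediate
10 | 9-borabicyclo[3.3.1]nonane | B1C2CCCC1CCC2 | starting material
11 | 4-hydroxy-3,5-diiodobenzoic acid | OC(=O)c1cc(I)c(O)c(I)c1 | starting material
12 | 9-[(3R,4R,5E)-4,7-dihydroxy-3,7-dimethyloct-5-en-1-yl]-9-borabicyclo[3.3.1]nonane (not isolated; hydroxyls shown free) | B1(CC[C@@H](C)[C@@H](O)/C=C/C(C)(C)O)C2CCCC1CCC2 | intermediate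
13 | 4-hydroxy-3-[(3R,4R,5E)-4,7-dihydroxy-3,7-dimethyloct-5-en-1-yl]-5-iodobenzoic acid | OC(=O)c1cc(I)c(O)c(CC[C@@H](C)[C@@H](O)/C=C/C(C)(C)O)c1 | intermediate
14 | isoprene | C=CC(C)=C | starting material
15 | 7-[(3R,4R,5E)-4,7-dihydroxy-3,7-dimethyloct-5-en-1-yl]-2-(prop-1-en-2-yl)-2,3-dihydro-1-benzofuran-5-carboxylic acid (both C2 epimers) | CC(=C)C1Cc2cc(C(=O)O)cc(CC[C@@H](C)[C@@H](O)/C=C/C(C)(C)O)c2O1 | intermediate
16 | 7-[(3R,5E)-7-hydroxy-3,7-dimethyl-4-oxooct-5-en-1-yl]-2-(prop-1-en-2-yl)-2,3-dihydro-1-benzofuran-5-carboxylic acid (both C2 epimers) | CC(=C)C1Cc2cc(C(=O)O)cc(CC[C@@H](C)C(=O)/C=C/C(C)(C)O)c2O1 | intermediate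
17 | 3-[(2E)-4-(carboxyoxy)-3-methylbut-2-en-1-yl]-4-hydroxy-5-[(3R,5E)-7-hydroxy-3,7-dimethyl-4-oxooct-5-en-1-yl]benzoic acid (not isolated) | OC(=O)OC/C(C)=C/Cc1cc(C(=O)O)cc(CC[C@@H](C)C(=O)/C=C/C(C)(C)O)c1O | intermediate
18 | 4-hydroxy-3-[(2E)-4-hydroxy-3-methylbut-2-en-1-yl]-5-[(3R,5E)-7-hydroxy-3,7-dimethyl-4-oxooct-5-en-1-yl]benzoic acid | C/C(=C\Cc1cc(C(=O)O)cc(CC[C@@H](C)C(=O)/C=C/C(C)(C)O)c1O)CO | target

**Step count and risks**
Total step count: 6. Longest linear sequence: 6.

Step 6 (the proposed new step) is the most likely to fail. The opening is only mildly downhill and is pulled by loss of CO2 and phenoxide formation. The π-allyl may instead undergo β-hydride elimination to the aryl diene, be attacked at its internal terminus, or give some Z alkene. The centre α to the ketone may slowly epimerise if the pH drifts above about 10. The fallback uses known chemistry, sets out from 13 and comes back at 18. Activated MnO2 in CH2Cl2 oxidises the secondary allylic alcohol of 13 beside the free phenol to give 4-hydroxy-3-[(3R,5E)-7-hydroxy-3,7-dimethyl-4-oxooct-5-en-1-yl]-5-iodobenzoic acid F1. Stille coupling with tributyl(3-methylbut-2-en-1-yl)stannane (Pd(PPh3)4, CsF, DMF, 80 °C) gives 4-hydroxy-3-[(3R,5E)-7-hydroxy-3,7-dimethyl-4-oxooct-5-en-1-yl]-5-(3-methylbut-2-en-1-yl)benzoic acid F2. SeO2 (0.5 equiv) with t-BuOOH in CH2Cl2 at rt then hydroxylates the E-methyl group (ene reaction, then [2,3]-sigmatropic shift) to give 18. This replaces the ring opening by a C–H hydroxylation and never forms the dihydrofuran.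

Step 3 is the second risk. The unprotected diiodophenol acid may couple sluggishly, lose iodine by protodeiodination or couple twice, and excess 9-BBN is consumed by the free hydroxyls. The fallback sets out from 11 and 14 and comes back at 15. Larock annulation of 11 (2 equiv) with 14 is run first (Pd(OAc)2, NaHCO3, n-Bu4NCl, DMF, 65 °C) to give 7-iodo-2-(prop-1-en-2-yl)-2,3-dihydro-1-benzofuran-5-carboxylic acid F3. B-alkyl Suzuki coupling of F3 with borane 12 (PdCl2(dppf), K3PO4, 25–40 °C, so that aryl iodide insertion outruns ionisation of the allylic ether) then gives 15 directly. The phenol is thus masked before the coupling and the statistical step is moved to cheap material.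

Step 2 is the third risk. The free tertiary hydroxyl and the enal may erode yield or selectivity with the stoichiometric borane. The pairing of the isopinocampheyl series from (−)-α-pinene with Re-face attack follows the usual chair model and should be confirmed on the first batch by Mosher ester analysis of 9. The fallback sets out from 3 and comes back at 9. It is an iridium-catalysed transfer-hydrogenative anti-crotylation of 3 with racemic but-3-en-2-yl acetate ([Ir(cod)Cl]2, the SEGPHOS antipode that gives Re-face addition (expected (R)-SEGPHOS), 4-cyano-3-nitrobenzoic acid, Cs2CO3, i-PrOH, THF, 90 °C). It is catalytic, tolerates free hydroxyls and makes no compound outside the list (F0).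

**Further compounds**
F1 | step 6 | 4-hydroxy-3-[(3R,5E)-7-hydroxy-3,7-dimethyl-4-oxooct-5-en-1-yl]-5-iodobenzoic acid | OC(=O)c1cc(I)c(O)c(CC[C@@H](C)C(=O)/C=C/C(C)(C)O)c1
F2 | step 6 | 4-hydroxy-3-[(3R,5E)-7-hydroxy-3,7-dimethyl-4-oxooct-5-en-1-yl]-5-(3-methylbut-2-en-1-yl)benzoic acid | CC(C)=CCc1cc(C(=O)O)cc(CC[C@@H](C)C(=O)/C=C/C(C)(C)O)c1O
F3 | step 3 | 7-iodo-2-(prop-1-en-2-yl)-2,3-dihydro-1-benzofuran-5-carboxylic acid (racemic) | CC(=C)C1Cc2cc(C(=O)O)cc(I)c2O1
F0 | step 2 | none | none
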